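Everything rests on the C9–C10 bond. C10, the quaternary carbon shared by rings A and B, is γ to the C3 carbonyl, so ring A can be stored as a bicyclo[3.1.0]hexan-2-one whose cyclopropane is C1–C2–C10. In one operation a silyl Lewis acid lets C9 of a tethered Z-allylsilane open the C2–C10 fusion bond. Ring B closes, the five-membered ring grows into ring A, C9 and C10 are set, and the C8=C17 methylene appears. The precursor carries the C6–C12 chain on C5, anti to the C1 methylene and next to the C4 quaternary centre. C4 and C5 come from (R)-carvone, and the cyclopropane methylene is delivered externally to a cyclopentenone.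

Key step: step 16

Assumption: labdane numbering is used for all intermediates. Stereocentres that a later step erases (the carbinol and epoxide carbons of 5–7, C12 of 27, C15 of 30, C10 of F1/F2) are left open in the SMILES.

Step 1
Reactants: 1 (R)-(−)-carvone
Product: 2 (5R,6S)-2,6-dimethyl-5-(prop-1-en-2-yl)cyclohex-2-en-1-one (trans-6-methylcarvone)
Conditions: LiN(i-Pr)2, THF, −78 °C; MeI, −78 → 0 °C
Reagents that add atoms: iodomethane, SMILES CI
Why: Kinetic α′-deprotonation of the cross-conjugated enone and SN2 methylation of the lithium enolate (enolate alkylation) bring in C18, while C5 comes from the chiral pool and the new centre is planarised again in step 2.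

Step 2
Reactants: 2 trans-6-methylcarvone
Product: 3 (5S,6R)-6-(hydroxymethyl)-2,6-dimethyl-5-(prop-1-en-2-yl)cyclohex-2-en-1-one (CH2OH trans to isopropenyl)
Conditions: LiN(i-Pr)2, THF, −78 °C; CH2O (gas from cracked paraformaldehyde), −78 °C
Reagents that add atoms: formaldehyde, SMILES C=O
Why: Aldol addition of the fully substituted lithium enolate to monomeric formaldehyde occurs on the face opposite the neighbouring isopropenyl group, which sets the C4 quaternary centre with C19 trans and C18 cis to C10.

Step 3
Reactants: 3 hydroxymethyl ketone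
Product: 4 (5S,6R)-2,6-dimethyl-5-(prop-1-en-2-yl)-6-[(triisopropylsilyloxy)methyl]cyclohex-2-en-1-one
Conditions: i-Pr3SiOTf, 2,6-lutidine, CH2Cl2, 0 °C
Reagents that add atoms: triisopropylsilyl triflate, SMILES CC(C)[Si](OS(=O)(=O)C(F)(F)F)(C(C)C)C(C)C
Why: O-silylation of the neopentyl primary alcohol with a silyl triflate stops retro-aldol cleavage and installs a bulky ether whose oxygen stays a poor nucleophile in step 16.

Step 4
Reactants: 4 TIPS ether enone
Product: 5 1-vinyl tertiary allylic alcohol derived from 4 (vinyl on C3; carbinol configuration open)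
Conditions: CH2=CHMgBr, CeCl3, THF, −78 → 0 °C
Reagents that add atoms: vinylmagnesium bromide, SMILES C=C[Mg]Br
Why: Organocerium 1,2-addition suppresses conjugate addition, copes with the hindered non-enolisable carbonyl and attaches C2 to C3, and the carbinol centre disappears in step 6.

Step 5
Reactants: 5 tertiary allylic alcohol
Product: 6 epoxy alcohol (ring C7–C8 epoxide syn to the C3 hydroxyl; vinyl and isopropenyl intact)
Conditions: VO(acac)2 (cat.), t-BuOOH, CH2Cl2, 0 °C → rt
Reagents that add atoms: tert-butyl hydroperoxide, SMILES CC(C)(C)OO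
Why: Hydroxyl-directed vanadium-catalysed epoxidation selects the electron-rich trisubstituted allylic alkene over the monosubstituted vinyl group and the remote isopropenyl group and delivers oxygen syn to the hydroxyl.

Step 6
Reactants: 6 epoxy alcohol
Product: 8 (3S,4R)-4-methyl-5-oxo-3-(prop-1-en-2-yl)-4-[(triisopropylsilyloxy)methyl]hept-6-enal, via triol 7 (not isolated)
Conditions: H5IO6 (2.5 equiv), THF/H2O, 0 °C → rt
Reagents that add atoms: none
Why: Periodic acid hydrolyses the epoxide (water at the tertiary carbon) and then performs two Malaprade glycol cleavages that excise the former C(CH3) ring carbon as acetic acid, which frees C3 as the vinyl ketone and C7 as the aldehyde without touching C4 or C5.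

Step 7
Reactants: 8 seco vinyl ketone aldehyde
Product: 9 2-[(1S,5R)-2,5-dimethyl-4-oxo-5-[(triisopropylsilyloxy)methyl]cyclopent-2-en-1-yl]acetaldehyde (C6 arm cis to C19 arm)
Conditions: second-generation Hoveyda–Grubbs catalyst (5 mol %), toluene, 80 °C
Reagents that add atoms: none
Why: Ring-closing metathesis of the vinyl ketone with the isopropenyl group closes the ring C3–C2=C10–C5–C4 under neutral conditions with loss of ethene, helped by the geminal substitution at C4, so the γ centre C5 cannot epimerise.

Step 8
Reactants: 9 cyclopentenone aldehyde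
Product: 10 (4S,5R)-4-(2-hydroxyethyl)-3,5-dimethyl-5-[(triisopropylsilyloxy)methyl]cyclopent-2-en-1-one
Conditions: NaBH4 (0.3 equiv), MeOH/CH2Cl2, −78 °C
Reagents that add atoms: none
Why: Chemoselective borohydride reduction at low temperature works because the unhindered aldehyde reacts far faster than the conjugated ketone flanked by a quaternary carbon.

Step 9
Reactants: 10 hydroxyethyl cyclopentenone
Product: 11 (4S,5R)-4-(2-iodoethyl)-3,5-dimethyl-5-[(triisopropylsilyloxy)methyl]cyclopent-2-en-1-one
Conditions: I2, PPh3, imidazole, CH2Cl2, 0 °C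
Reagents that add atoms: iodine, SMILES II
Why: Appel iodination converts the primary alcohol by SN2 displacement of its alkoxyphosphonium salt under nearly neutral conditions that leave the enone and silyl ether alone.

Step 10
Reactants: 12 propane-1,3-diol
Product: 13 3-hydroxypropyl pivalate
Conditions: t-BuCOCl (0.3 equiv relative to diol), pyridine, CH2Cl2, 0 °C
Reagents that add atoms: pivaloyl chloride, SMILES CC(C)(C)C(=O)Cl
Why: Nucleophilic acyl substitution on the symmetrical diol used in excess gives the mono-ester.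

Step 11
Reactants: 13 3-hydroxypropyl pivalate
Product: 14 3-oxopropyl pivalate
Conditions: TEMPO (cat.), PhI(OAc)2, CH2Cl2, rt
Reagents that add atoms: none
Why: Oxoammonium (TEMPO) oxidation stops at the aldehyde, and its base-free medium avoids β-elimination of pivalate.

Step 12
Reactants: 14 3-oxopropyl pivalate
Product: 15 4,4-dibromobut-3-en-1-yl pivalate
Conditions: CBr4, PPh3, CH2Cl2, 0 °C
Reagents that add atoms: tetrabromomethane, SMILES BrC(Br)(Br)Br
Why: Ramirez dibromoolefination (first stage of the Corey–Fuchs sequence) converts the aldehyde carbon C9 into the C9=C8Br2 unit under non-basic conditions.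

Step 13
Reactants: 11 iodoethyl cyclopentenone; 15 dibromoalkene
Product: 17 (4S,5R)-4-[(3Z)-3-bromo-6-(pivaloyloxy)hex-3-en-1-yl]-3,5-dimethyl-5-[(triisopropylsilyloxy)methyl]cyclopent-2-en-1-one, via alkylzinc iodide 16 (not isolated)
Conditions: Zn dust, LiCl, THF, 35 °C; then 15, PdCl2(DPEphos) (3 mol %), THF, 0 °C → rt
Reagents that add atoms: none
Why: Zinc insertion gives a ketone-tolerant alkylzinc iodide, and Negishi coupling of a 1,1-dibromoalkene takes place first at the less hindered C–Br bond trans to the alkyl substituent, which places C7 trans to C11 and leaves bromine cis to C11.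

Step 14
Reactants: 17 bromoalkenyl cyclopentenone
Product: 18 (1S,3R,4S,5S)-4-[(3Z)-3-bromo-6-(pivaloyloxy)hex-3-en-1-yl]-3,5-dimethyl-3-[(triisopropylsilyloxy)methyl]bicyclo[3.1.0]hexan-2-one (C1 methylene anti to the C6 chain)
Conditions: Me3S(O)I, NaH, DMSO, rt
Reagents that add atoms: trimethylsulfoxonium iodide, SMILES C[S+](C)(C)=O.[I-]
Why: In this Corey–Chaykovsky cyclopropanation the sulfoxonium ylide adds in conjugate fashion to C10 from the face opposite the C6 chain on C5 and the C19 arm on C4, and the enolate displaces dimethyl sulfoxide on the same face, so C2 and C10 are set with C1 anti to the chain.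

Step 15
Reactants: 18 bromoalkenyl bicyclo[3.1.0]hexanone
Product: 19 (1S,3R,4S,5S)-3,5-dimethyl-4-[(3Z)-6-(pivaloyloxy)-3-[(trimethylsilyl)methyl]hex-3-en-1-yl]-3-[(triisopropylsilyloxy)methyl]bicyclo[3.1.0]hexan-2-one (key-step precursor)
Conditions: Me3SiCH2MgCl, ZnCl2, THF, 0 °C; then 18, Pd(P(t-Bu)3)2 (5 mol %), THF, rt → 40 °C
Reagents that add atoms: (trimethylsilyl)methylmagnesium chloride, SMILES C[Si](C)(C)C[Mg]Cl
Why: Negishi coupling of the remaining alkenyl bromide with the silylmethylzinc reagent, which has no β-hydrogen, proceeds with retention of geometry on a bulky trialkylphosphine complex of zerovalent palladium and installs the Z-allylsilane (C11 cis to CH2SiMe3) last, so it meets neither acid nor base before step 16.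

Step 16
Reactants: 19 allylsilane bicyclo[3.1.0]hexanone
Product: 21 3-oxo-19-(triisopropylsilyloxy)-13,14,15,16-tetranor-ent-labd-8(17)-en-12-yl pivalate (trans-decalin; C19 and C20 axial on one face; H5 and H9 on the other), via silyl enol ether 20 (not isolated)
Conditions: Me3SiOTf (0.3 equiv), 2,6-di-tert-butyl-4-methylpyridine (0.1 equiv), CH2Cl2, −78 → −20 °C; then 1 M HCl, THF, 0 °C
Reagents that add atoms: none
Why: Proposed new method: Me3SiOTf silylates the C3 carbonyl oxygen, the acyl cyclopropane polarises so that the bond from C2 to the fully substituted C10 stretches, C9 of the allylsilane attacks C10 from the side opposite C2, the β-silyl cation at C8 gives up Me3Si+ (regenerating Me3SiOTf) to leave the C8=C17 methylene, and silyl enol ether 20 is hydrolysed to ketone 21, with relief of cyclopropane strain paying for bond formation at a neopentyl-type carbon. The closest known reaction types are the Lewis-acid homoconjugate opening of cyclopropyl ketones by tethered alkenes, the acid-induced ring expansion of bicyclo[3.1.0]hexan-2-ones at the fusion bond and the intramolecular Hosomi–Sakurai reaction. Ring B closes in a 6-exo-tet mode at C10 (6-endo with respect to the C8=C9 π bond) through a chair, and the same bond cleavage turns the five-membered ring into six-membered ring A. C10 is set by inversion, because the C6 tether lies on the face opposite C1 and C20 therefore ends axial and anti to H5 (trans-decalin), and C9 is set by the Z-alkene geometry, which places C11, trans to C7, equatorial in the chair. The step needs cleavage of the C2–C10 fusion bond rather than the better aligned outer C1–C2 bond, and this is secured by the tertiary character of C10, by a tether that can reach only C10 and by the absence of any external nucleophile. The hindered pyridine removes adventitious acid that would protodesilylate the allylsilane, and the bulk of the TIPS group keeps the C19 oxygen from competing for C10.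

Step 17
Reactants: 21 decalone pivalate
Product: 22 19-(triisopropylsilyloxy)-13,14,15,16-tetranor-ent-labd-8(17)-ene-3α,12-diol (C3 hydroxyl equatorial)
Conditions: LiAlH4, THF, 0 °C
Reagents that add atoms: none
Why: In this hydride reduction LiAlH4 attacks the C3 ketone along the axial trajectory from the face opposite the axial C19 arm, which gives the equatorial alcohol, and it cleaves the pivalate in the same operation.

Step 18
Reactants: 22 diol
Product: 23 3α-hydroxy-19-(triisopropylsilyloxy)-13,14,15,16-tetranor-ent-labd-8(17)-en-12-al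
Conditions: TEMPO (cat.), PhI(OAc)2, CH2Cl2, rt
Reagents that add atoms: none
Why: TEMPO oxoammonium oxidation distinguishes the unhindered primary C12 alcohol from the neopentyl secondary C3 alcohol and stops at the aldehyde.

Step 19
Reactants: 24 3-bromofuran
Product: 25 3-bromo-2-(trimethylsilyl)furan
Conditions: LiN(i-Pr)2, THF, −78 °C; Me3SiCl
Reagents that add atoms: chlorotrimethylsilane, SMILES C[Si](C)(C)Cl
Why: Deprotonation occurs at furan C2, the position flanked by oxygen and bromine, and C-silylation marks the carbon that will become the lactone carbonyl C16.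

Step 20
Reactants: 23 aldehyde; 25 3-bromo-2-(trimethylsilyl)furan
Product: 27 15,16-epoxy-16-(trimethylsilyl)-19-(triisopropylsilyloxy)-ent-labda-8(17),13(16),14-triene-3α,12-diol (C12 epimers), via 3-lithio-2-(trimethylsilyl)furan 26 (not isolated)
Conditions: 25 (2.3 equiv), n-BuLi, Et2O, −78 °C; then 23, −78 °C
Reagents that add atoms: none
Why: Bromine–lithium exchange at −78 °C gives the 3-furyllithium, which adds 1,2 to the aldehyde after one equivalent is consumed by the C3 hydroxyl, and the mixture at C12 does not matter because step 21 erases that centre.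

Step 21
Reactants: 27 furyl carbinols
Product: 28 15,16-epoxy-3α-hydroxy-16-(trimethylsilyl)-19-(triisopropylsilyloxy)-ent-labda-8(17),13(16),14-trien-12-one
Conditions: MnO2, CH2Cl2, rt
Reagents that add atoms: none
Why: MnO2 oxidises only the activated furyl carbinol and leaves the saturated C3 alcohol untouched.

Step 22
Reactants: 28 furyl ketone
Product: 29 (12R)-15,16-epoxy-16-(trimethylsilyl)-19-(triisopropylsilyloxy)-ent-labda-8(17),13(16),14-triene-3α,12-diol
Conditions: (S)-Me-CBS oxazaborolidine (20 mol %), catecholborane (3 equiv), toluene, −78 °C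
Reagents that add atoms: none
Why: In this Corey–Bakshi–Shibata reduction the 2-silyl-3-furyl group acts as the large substituent and C11H2 as the small one, so the (S)-catalyst should give the 12R alcohol as it gives (R)-carbinols from aryl alkyl ketones, and catecholborane does not hydroborate the C8=C17 alkene at this temperature.

Step 23
Reactants: 29 (12R)-furyl carbinol
Product: 31 (12R)-3α,12-dihydroxy-19-(triisopropylsilyloxy)-ent-labda-8(17),13-dien-16,15-olide, via γ-hydroxybutenolide 30 (not isolated)
Conditions: O2, visible light, rose bengal (cat.), CH2Cl2/MeOH, −78 °C; then NaBH4, 0 °C; 1 M HCl work-up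
Reagents that add atoms: dioxygen, SMILES O=O
Why: Singlet oxygen adds [4+2] to the electron-rich silylfuran much faster than it undergoes the ene reaction with a 1,1-disubstituted alkene, silyl migration fixes the carbonyl at the carbon that carried silicon (C16), and borohydride reduction of the masked C15 aldehyde followed by acid lactonisation gives the α-substituted butenolide.

Step 24
Reactants: 31 TIPS-protected butenolide
Product: 32 (12R)-3α,12,19-trihydroxy-ent-labda-8(17),13-dien-16,15-olide (target CNP0270153.1)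
Conditions: HF·pyridine, THF, 0 °C → rt
Reagents that add atoms: none
Why: Fluoride cleavage of the Si–O bond in a mildly acidic medium spares the base-sensitive butenolide, the C12 allylic alcohol and the exocyclic alkene.

Compound list
1 | (R)-(−)-carvone | O=C1C(C)=CC[C@@H](C(C)=C)C1 | starting material
2 | (5R,6S)-6-methylcarvone | O=C1C(C)=CC[C@@H](C(C)=C)[C@@H]1C | intermediate
3 | (5S,6R)-6-(hydroxymethyl)-6-methylcarvone | O=C1C(C)=CC[C@@H](C(C)=C)[C@]1(C)CO | intermediate
4 | TIPS ether of 3 | O=C1C(C)=CC[C@@H](C(C)=C)[C@]1(C)CO[Si](C(C)C)(C(C)C)C(C)C | intermediate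
5 | 1-vinyl tertiary allylic alcohol | OC1(C=C)C(C)=CC[C@@H](C(C)=C)[C@]1(C)CO[Si](C(C)C)(C(C)C)C(C)C | intermediate
6 | epoxy alcohol | OC1(C=C)C2(C)OC2C[C@@H](C(C)=C)[C@]1(C)CO[Si](C(C)C)(C(C)C)C(C)C | intermediate
7 | triol | OC1(C=C)C(C)(O)C(O)C[C@@H](C(C)=C)[C@]1(C)CO[Si](C(C)C)(C(C)C)C(C)C | intermediate
8 | seco vinyl ketone aldehyde | C=CC(=O)[C@@](C)(CO[Si](C(C)C)(C(C)C)C(C)C)[C@@H](CC=O)C(C)=C | intermediate
9 | cyclopentenone aldehyde | O=C1C=C(C)[C@H](CC=O)[C@]1(C)CO[Si](C(C)C)(C(C)C)C(C)C | intermediate
10 | hydroxyethyl cyclopentenone | O=C1C=C(C)[C@H](CCO)[C@]1(C)CO[Si](C(C)C)(C(C)C)C(C)C | intermediate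
11 | iodoethyl cyclopentenone | O=C1C=C(C)[C@H](CCI)[C@]1(C)CO[Si](C(C)C)(C(C)C)C(C)C | intermediate
12 | propane-1,3-diol | OCCCO | starting material
13 | 3-hydroxypropyl pivalate | CC(C)(C)C(=O)OCCCO | intermediate
14 | 3-oxopropyl pivalate | CC(C)(C)C(=O)OCCC=O | intermediate
15 | 4,4-dibromobut-3-en-1-yl pivalate | CC(C)(C)C(=O)OCCC=C(Br)Br | intermediate
16 | alkylzinc iodide from 11 | O=C1C=C(C)[C@H](CC[Zn]I)[C@]1(C)CO[Si](C(C)C)(C(C)C)C(C)C | intermediate
17 | (Z)-bromoalkenyl cyclopentenone | O=C1C=C(C)[C@H](CC/C(Br)=C/CCOC(=O)C(C)(C)C)[C@]1(C)CO[Si](C(C)C)(C(C)C)C(C)C | intermediate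
18 | (Z)-bromoalkenyl bicyclo[3.1.0]hexan-2-one | O=C1[C@H]2C[C@@]2(C)[C@H](CC/C(Br)=C/CCOC(=O)C(C)(C)C)[C@]1(C)CO[Si](C(C)C)(C(C)C)C(C)C | intermediate
19 | Z-allylsilane bicyclo[3.1.0]hexan-2-one (key-step precursor) | O=C1[C@H]2C[C@@]2(C)[C@H](CC/C(C[Si](C)(C)C)=C/CCOC(=O)C(C)(C)C)[C@]1(C)CO[Si](C(C)C)(C(C)C)C(C)C | intermediate
20 | C2=C3 trimethylsilyl enol ether of 21 | C=C1CC[C@@H]2[C@](C)(CO[Si](C(C)C)(C(C)C)C(C)C)C(O[Si](C)(C)C)=CC[C@@]2(C)[C@@H]1CCOC(=O)C(C)(C)C | intermediate
21 | 3-oxo-8(17)-ene trans-decalin, C12 pivalate, C19 TIPS ether (key-step product) | C=C1CC[C@@H]2[C@](C)(CO[Si](C(C)C)(C(C)C)C(C)C)C(=O)CC[C@@]2(C)[C@@H]1CCOC(=O)C(C)(C)C | intermediate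
22 | 3α,12-diol | C=C1CC[C@@H]2[C@](C)(CO[Si](C(C)C)(C(C)C)C(C)C)[C@H](O)CC[C@@]2(C)[C@@H]1CCO | intermediate
23 | C12 aldehyde | C=C1CC[C@@H]2[C@](C)(CO[Si](C(C)C)(C(C)C)C(C)C)[C@H](O)CC[C@@]2(C)[C@@H]1CC=O | intermediate
24 | 3-bromofuran | Brc1ccoc1 | starting material
25 | 3-bromo-2-(trimethylsilyl)furan | C[Si](C)(C)c1occc1Br | intermediate
26 | 3-lithio-2-(trimethylsilyl)furan | [Li]c1ccoc1[Si](C)(C)C | intermediate
27 | furyl carbinols (C12 epimers) | C=C1CC[C@@H]2[C@](C)(CO[Si](C(C)C)(C(C)C)C(C)C)[C@H](O)CC[C@@]2(C)[C@@H]1CC(O)c1ccoc1[Si](C)(C)C | intermediate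
28 | furyl ketone | C=C1CC[C@@H]2[C@](C)(CO[Si](C(C)C)(C(C)C)C(C)C)[C@H](O)CC[C@@]2(C)[C@@H]1CC(=O)c1ccoc1[Si](C)(C)C | intermediate
29 | (12R)-furyl carbinol | C=C1CC[C@@H]2[C@](C)(CO[Si](C(C)C)(C(C)C)C(C)C)[C@H](O)CC[C@@]2(C)[C@@H]1C[C@@H](O)c1ccoc1[Si](C)(C)C | intermediate
30 | γ-hydroxybutenolide (C15 epimers) | C=C1CC[C@@H]2[C@](C)(CO[Si](C(C)C)(C(C)C)C(C)C)[C@H](O)CC[C@@]2(C)[C@@H]1C[C@@H](O)C1=CC(O)OC1=O | intermediate
31 | TIPS-protected butenolide | C=C1CC[C@@H]2[C@](C)(CO[Si](C(C)C)(C(C)C)C(C)C)[C@H](O)CC[C@@]2(C)[C@@H]1C[C@@H](O)C1=CCOC1=O | intermediate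
32 | (12R)-3α,12,19-trihydroxy-ent-labda-8(17),13-dien-16,15-olide | C=C1CC[C@@H]2[C@](C)(CO)[C@H](O)CC[C@@]2(C)[C@@H]1C[C@@H](O)C1=CCOC1=O | target

Total step count: 24. Longest linear sequence: 20 steps (1–9, 13–18, 20–24).

Steps most likely to fail

1. Step 16 (key step).
- **What may go wrong:** The allylsilane may be protodesilylated before the cyclopropane is engaged. The better aligned outer C1–C2 bond may open instead. There may also be no reaction at temperatures the allylsilane tolerates.
- **Fallback:** It uses known chemistry, a stepwise ionisation in place of the concerted strain release. It sets out from 18 and comes back at 21. Anhydrous HCl in CH2Cl2 at 0 °C expands the bicyclo[3.1.0]hexan-2-one at the fusion bond to the tertiary chloro cyclohexanone F1, and the alkenyl bromide is inert to the acid. Negishi coupling with Me3SiCH2ZnCl and Pd(P(t-Bu)3)2, as in step 15, gives the allylsilane chloro ketone F2. TiCl4 in CH2Cl2 at −78 °C then ionises the tertiary chloride. The allylsilane captures the C10 cation through the chair–chair arrangement (Lewis-acid tert-alkylation of an allylsilane) and gives 21.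

2. Step 14.
- **What may go wrong:** Conjugate addition to the fully substituted β-carbon C10 may be slow. Competing γ-deprotonation would epimerise C5.
- **Fallback:** It replaces the ylide by a stepwise conjugate addition and 1,3-elimination. It sets out from 17 and comes back at 18. (i-PrO)Me2SiCH2MgCl with CuBr·SMe2 (cat.) and Me3SiCl in THF at −78 °C adds to C10 anti to the C6 chain and gives the trimethylsilyl enol ether F3. Dilute acid hydrolyses F3 to the silylmethyl cyclopentanone F4. Tamao oxidation (H2O2, KF, KHCO3, THF/MeOH) gives the hydroxymethyl cyclopentanone F5, and MsCl/Et3N gives the mesylate F6. LiN(SiMe3)2 in THF (−78 → 0 °C) closes the cyclopropane by 3-exo-tet alkylation of the C2 enolate and gives 18.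

3. Step 6.
- **What may go wrong:** The vinyl group may undergo semipinacol migration during acid opening of the hydroxy epoxide. The second glycol cleavage may stay incomplete.
- **Fallback:** It cleaves the ring first and adds the vinyl group afterwards. It sets out from 4 and comes back at 10. H2O2/NaOH in MeOH at 0 °C gives the epoxy ketone F7, and dilute H2SO4 in THF/H2O gives the dihydroxy ketone F8. NaIO4 cleaves F8 to the acid aldehyde F9. NaBH4 followed by acidification gives the δ-lactone F10. CH2=CHMgBr in THF at −78 °C adds once, because the tetrahedral alkoxide persists until the quench, and gives the hydroxy vinyl ketone F11. Ring-closing metathesis with the catalyst of step 7 then gives 10.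

Further compounds
F1 | step 16 | 4-chloro-4-methylcyclohexanone with bromoalkenyl chain (C10 open) | O=C1CCC(C)(Cl)[C@H](CC/C(Br)=C/CCOC(=O)C(C)(C)C)[C@]1(C)CO[Si](C(C)C)(C(C)C)C(C)C
F2 | step 16 | 4-chloro-4-methylcyclohexanone with Z-allylsilane chain (C10 open) | O=C1CCC(C)(Cl)[C@H](CC/C(C[Si](C)(C)C)=C/CCOC(=O)C(C)(C)C)[C@]1(C)CO[Si](C(C)C)(C(C)C)C(C)C
F3 | step 14 | trimethylsilyl enol ether of the conjugate adduct | C[Si](C)(C)OC1=C[C@@](C)(C[Si](C)(C)OC(C)C)[C@H](CC/C(Br)=C/CCOC(=O)C(C)(C)C)[C@]1(C)CO[Si](C(C)C)(C(C)C)C(C)C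
F4 | step 14 | 3-[(isopropoxydimethylsilyl)methyl]-3-methylcyclopentanone | O=C1C[C@@](C)(C[Si](C)(C)OC(C)C)[C@H](CC/C(Br)=C/CCOC(=O)C(C)(C)C)[C@]1(C)CO[Si](C(C)C)(C(C)C)C(C)C
F5 | step 14 | 3-(hydroxymethyl)-3-methylcyclopentanone | O=C1C[C@@](C)(CO)[C@H](CC/C(Br)=C/CCOC(=O)C(C)(C)C)[C@]1(C)CO[Si](C(C)C)(C(C)C)C(C)C
F6 | step 14 | mesylate of F5 | O=C1C[C@@](C)(COS(C)(=O)=O)[C@H](CC/C(Br)=C/CCOC(=O)C(C)(C)C)[C@]1(C)CO[Si](C(C)C)(C(C)C)C(C)C
F7 | step 6 | epoxy ketone from 4 | O=C1C2(C)OC2C[C@@H](C(C)=C)[C@]1(C)CO[Si](C(C)C)(C(C)C)C(C)C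
F8 | step 6 | dihydroxy ketone | O=C1C(C)(O)C(O)C[C@@H](C(C)=C)[C@]1(C)CO[Si](C(C)C)(C(C)C)C(C)C
F9 | step 6 | C3 acid C7 aldehyde | OC(=O)[C@@](C)(CO[Si](C(C)C)(C(C)C)C(C)C)[C@@H](CC=O)C(C)=C
F10 | step 6 | δ-lactone (C3 carbonyl, C7 oxygen) | O=C1OCC[C@@H](C(C)=C)[C@]1(C)CO[Si](C(C)C)(C(C)C)C(C)C
F11 | step 6 | hydroxy vinyl ketone | C=CC(=O)[C@@](C)(CO[Si](C(C)C)(C(C)C)C(C)C)[C@@H](CCO)C(C)=C
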